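**Plan**

- The retrosynthesis cuts the N1–CH3 bond first, the only bond to an sp3 carbon, and then the four C–Br bonds at C2, C3, C4 and C5, which leads back to pyrrole.
- Forward, the pyrrole ring is bought intact and no ring is formed: one exhaustive NBS bromination installs all four bromines, and the methyl group is joined to nitrogen last.
- The feature that makes the last step possible is the N1–H of the perbrominated ring. The bromines on C2 to C5 acidify it enough for K2CO3, and they leave no ring C–H where C-alkylation could compete.
- The target is planar and achiral with no stereocentre, so no stereochemistry has to be set.

Key step: step 2

Assumption: tetrabromopyrrole 3 is expected to be sensitive to light and acid, so it is washed cold with aqueous Na2S2O3, kept as a concentrated solution shielded from light, and methylated the same day.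

**Route**

Step 1
Reactants: 1 pyrrole; 2 N-bromosuccinimide
Product: 3 2,3,4,5-tetrabromo-1H-pyrrole
Conditions: NBS (4.05 equiv), THF, −78 °C to −10 °C, dark, argon
Reagents that add atoms: N-bromosuccinimide, O=C1CCC(=O)N1Br
Why: Exhaustive electrophilic aromatic substitution, in which the π-excessive pyrrole takes bromine from NBS at C2 and C5 and then at C3 and C4, the succinimide by-product is non-acidic so the acid-triggered polymerisation seen with Br2 and HBr is avoided, and four equivalents stop the reaction once no ring C–H remains.

Step 2
Reactants: 3 2,3,4,5-tetrabromo-1H-pyrrole; 4 iodomethane
Product: 6 2,3,4,5-tetrabromo-1-methyl-1H-pyrrole, via potassium tetrabromopyrrolide 5 (not isolated)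
Conditions: K2CO3 (2 equiv), MeI (1.5 equiv), DMF, 0 °C to rt, dark
Reagents that add atoms: iodomethane, CI
Why: K2CO3 removes the N1–H proton, which the four bromines on C2 to C5 make far more acidic than that of pyrrole, to give potassium pyrrolide 5, and the nitrogen of 5 then displaces iodide from iodomethane in an SN2 reaction that forms the N1–CH3 bond. The closest known reaction type is the carbonate-mediated N-alkylation of polyhalogenated and acyl-substituted pyrroles with primary alkyl halides. No ring is closed and no stereocentre is created, so neither a mode of closure nor a controlling element is involved. The selectivity needed is N- over C-alkylation of the ambident anion; the substrate secures it, because every ring carbon already carries bromine and attack there would give a non-aromatic quaternary 2H- or 3H-pyrrole, and the dissociated potassium ion pair in DMF reinforces it. Iodomethane is the smallest carbon electrophile available, which offsets the hindrance from the bromines on C2 and C5, and the N-methyl product has no acidic proton and should be more robust than 3, so it can be filtered through silica with hexane and crystallised.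

**Compound list**

1 | pyrrole (1H-pyrrole) | c1cc[nH]c1 | starting material
2 | N-bromosuccinimide (1-bromopyrrolidine-2,5-dione) | O=C1CCC(=O)N1Br | starting material
3 | 2,3,4,5-tetrabromo-1H-pyrrole | Brc1[nH]c(Br)c(Br)c1Br | intermediate
4 | iodomethane | CI | starting material
5 | potassium 2,3,4,5-tetrabromopyrrol-1-ide | [K+].Brc1[n-]c(Br)c(Br)c1Br | intermediate
6 | 2,3,4,5-tetrabromo-1-methyl-1H-pyrrole | Cn1c(Br)c(Br)c(Br)c1Br | target

**Totals**

Total step count: 2
Longest linear sequence: 2 steps (1 to 3 to 6)

**Steps most likely to fail**

The route has only two steps, so both are ranked here, the riskier first.

1. Step 1. Bromination may stop short and leave tribrominated material, and the perbrominated N–H pyrrole may decompose under light or traces of acid while it is concentrated. Fallback: set out from pyrrole 1 and reverse the order of the two bond-forming events. N-Methylation of 1 with KOH and iodomethane 4 in DMSO at room temperature should give 1-methyl-1H-pyrrole F1, a stable liquid that can be distilled. Exhaustive bromination of it with NBS 2 (4 equiv) in THF from −78 °C should then give the target directly. This path rejoins the route at 6 and never handles the sensitive compound 3.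

2. Step 2. Alkylation of the weakly nucleophilic anion, hindered on both sides of nitrogen, may be slow, so that base- or light-induced degradation of the precursor competes. Fallback: set out from 3 and form the same N1–CH3 bond under neutral conditions by a Mitsunobu reaction with methanol, PPh3 and diisopropyl azodicarboxylate in THF at 0 °C to room temperature. Here the alcohol is activated as an alkoxyphosphonium electrophile and the acidic N–H acts as the pronucleophile, so no free pyrrolide builds up in a basic medium. This path rejoins the route at 6 and makes no new compound (F0).

**Further compounds**

F1 | step 1 | 1-methyl-1H-pyrrole | Cn1cccc1
F0 | step 2 | none | none
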